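## Retrosynthetic overview

- Feature: ring carbons C1–C6 plus the ester carbon C7 are a benzoate skeleton (shikimate numbering: C1 bears CO2Me, C2 is the vinyl CH, C3 OAc, C4 O-propanoyl, C5 O-(R)-2-methylbutanoyl, C6 is CH2). The C3–O stereocentre has the sense that toluene dioxygenase creates at the carbon meta to a ring substituent.
- C1=C2 and the C6 methylene come from a C6=C1 enoate carrying an extra acetate on C2: hydride adds at C6 and the C2 oxygen is expelled.
- The C5 ester and C4 oxygen come from a C4–C5 epoxide, syn to the C3 oxygen, opened anti at allylic C5 by the acid. The epoxide comes from the C4=C5 alkene under direction by the C3 hydroxyl.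
- Key disconnection: C2–O and C3–O come from methyl benzoate and O2 by enzymatic cis-dihydroxylation of the ortho–meta bond.
- Rings: the single carbocycle is never closed; it is the benzene ring of methyl benzoate, dearomatised in the first step.

Key step: step 1

Convention and assumption: positions are given in shikimate numbering throughout; "up" is the face that receives the two enzymatic hydroxyls. (R)-2-Methylbutanoic acid is taken as purchasable in high enantiomeric purity. The target is (3R,4S,5R) with a (2R) acyl group: C3–O and C4–O up, C5–O down.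

## Route

Step 1
Reactants: 1 methyl benzoate
Product: 2 methyl (5S,6R)-5,6-dihydroxycyclohexa-1,3-diene-1-carboxylate (C2–OH and C3–OH both up; diene C4=C5/C6=C1)
Conditions: Escherichia coli JM109(pDTG601A) whole cells expressing toluene dioxygenase (IPTG-induced), glucose feed, air sparge, mineral salts medium pH 6.8–7.2, 30–35 °C; cell removal, EtOAc extraction; 2 kept cold in solution and used at once
Reagents that add atoms: dioxygen, O=O
Why: Toluene dioxygenase is a Rieske non-heme iron oxygenase in which electrons from NADH pass through reductase, ferredoxin and the [2Fe-2S] cluster to a mononuclear iron site, where side-on bound dioxygen is reduced to a trivalent-iron hydroperoxo (or pentavalent-iron oxo-hydroxo) species that delivers both oxygen atoms to one face of the C2–C3 bond of the bound arene; the closest known reaction is the cis-dihydroxylation of toluene and of benzoate esters by this same enzyme. No ring is closed: two C–O bonds form and the arene becomes the C4=C5/C6=C1 diene. Both new stereocentres (C2 and C3; 6R and 5S in diene numbering) are fixed by the active site, which holds the ester where the methyl group of toluene normally sits and presents one face of the ortho–meta bond to iron, cis delivery making the two hydroxyls syn. The step needs ortho–meta regioselectivity (not ipso–ortho, as benzoate dioxygenases give with the free acid) and a single enantiofacial sense, and the neutral, compact methyl ester should secure both because it is recognised as a toluene-like substituent. Over-oxidation to the catechol should not occur because the recombinant host carries no cis-diol dehydrogenase.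

Step 2
Reactants: 2 methyl (5S,6R)-5,6-dihydroxycyclohexa-1,3-diene-1-carboxylate
Product: 3 methyl (1S,4R,5R,6R)-4,5-dihydroxy-7-oxabicyclo[4.1.0]hept-2-ene-3-carboxylate (C4–C5 epoxide up, cis to both hydroxyls)
Conditions: mCPBA (1.1 equiv), solid NaHCO3, CH2Cl2, 0 °C; aq. Na2S2O3/NaHCO3 wash
Reagents that add atoms: mCPBA (3-chloroperoxybenzoic acid), O=C(OO)c1cccc(Cl)c1
Why: Henbest hydroxyl-directed peracid epoxidation: the allylic C3–OH hydrogen-bonds the peracid and delivers oxygen to its own face of the electron-richer C4=C5 bond (C6=C1 is deactivated by the ester), which sets C4 and C5 with the epoxide syn to the diol.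

Step 3
Reactants: 3 methyl (1S,4R,5R,6R)-4,5-dihydroxy-7-oxabicyclo[4.1.0]hept-2-ene-3-carboxylate
Product: 4 methyl (1S,4R,5R,6S)-4,5-diacetoxy-7-oxabicyclo[4.1.0]hept-2-ene-3-carboxylate (C2–OAc, C3–OAc, epoxide, all up)
Conditions: Ac2O (3 equiv), pyridine, DMAP (5 mol%), CH2Cl2, 0 °C
Reagents that add atoms: acetic anhydride, CC(=O)OC(C)=O
Why: Nucleophile-catalysed O-acylation of the two secondary alcohols touches no stereocentre, and the epoxide survives because the cis C3 oxygen cannot reach C4 from the backside (no Payne rearrangement).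

Step 4
Reactants: 4 methyl (1S,4R,5R,6S)-4,5-diacetoxy-7-oxabicyclo[4.1.0]hept-2-ene-3-carboxylate; 5 (R)-2-methylbutanoic acid
Product: 6 methyl (3R,4S,5S,6R)-5,6-diacetoxy-4-hydroxy-3-{[(2R)-2-methylbutanoyl]oxy}cyclohex-1-ene-1-carboxylate (C2–OAc up, C3–OAc up, C4–OH up, C5–O-acyl down, C6=C1)
Conditions: 5 (3 equiv), Sc(OTf)3 (5 mol%), CH2Cl2, −20 → 0 °C; cold aq. NaHCO3 wash (excess 5 recovered); crude 6 taken on at once
Reagents that add atoms: (R)-2-methylbutanoic acid (5), CC[C@@H](C)C(=O)O
Why: Lewis-acid-catalysed acidolysis of a vinyl epoxide (a γ,δ-epoxy-α,β-unsaturated ester) by SN2 opening: the acid attacks the allylic γ-carbon C5 anti to the epoxide oxygen from the open lower face, inverting C5 (ester down) and leaving the C4 oxygen up, while C4 is deactivated by the adjacent C3 acetate, which is cis to the epoxide and so cannot participate.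

Step 5
Reactants: 6 methyl (3R,4S,5S,6R)-5,6-diacetoxy-4-hydroxy-3-{[(2R)-2-methylbutanoyl]oxy}cyclohex-1-ene-1-carboxylate
Product: 7 methyl (3R,4S,5R,6R)-5,6-diacetoxy-3-{[(2R)-2-methylbutanoyl]oxy}-4-(propanoyloxy)cyclohex-1-ene-1-carboxylate
Conditions: (EtCO)2O (2 equiv), pyridine, DMAP (10 mol%), CH2Cl2, 0 °C
Reagents that add atoms: propanoic anhydride, CCC(=O)OC(=O)CC
Why: DMAP-catalysed acylation of the one remaining secondary alcohol, run cold on fresh 6 so that acylation should outrun acetyl migration from C3 to C4; no stereocentre is touched.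

Step 6
Reactants: 7 methyl (3R,4S,5R,6R)-5,6-diacetoxy-3-{[(2R)-2-methylbutanoyl]oxy}-4-(propanoyloxy)cyclohex-1-ene-1-carboxylate
Product: 9 methyl (3R,4S,5R)-3-acetoxy-5-{[(2R)-2-methylbutanoyl]oxy}-4-(propanoyloxy)cyclohex-1-ene-1-carboxylate (CNP0403577.1), via copper enolate 8 (not isolated)
Conditions: [(Ph3P)CuH]6 (0.2 equiv of hexamer), anhydrous degassed toluene, 0 °C → rt; aq. NH4Cl
Reagents that add atoms: none
Why: Conjugate reduction with β-elimination, the SN2′ reduction known for Morita–Baylis–Hillman acetates: hydrocupration of the enoate puts hydride on C6 and generates the C1 copper enolate 8, which expels the only β-leaving group (the C2 acetate), so the alkene moves to C1=C2 and C6 becomes CH2, while copper hydride leaves the other four esters and the C3, C4 and C5 stereocentres untouched.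

## Compound list

1 | methyl benzoate | COC(=O)c1ccccc1 | starting material
2 | methyl (5S,6R)-5,6-dihydroxycyclohexa-1,3-diene-1-carboxylate | C1=CC=C(C(=O)OC)[C@@H](O)[C@H]1O | intermediate
3 | methyl (1S,4R,5R,6R)-4,5-dihydroxy-7-oxabicyclo[4.1.0]hept-2-ene-3-carboxylate | COC(=O)C1=C[C@@H]2O[C@@H]2[C@H](O)[C@@H]1O | intermediate
4 | methyl (1S,4R,5R,6S)-4,5-diacetoxy-7-oxabicyclo[4.1.0]hept-2-ene-3-carboxylate | COC(=O)C1=C[C@@H]2O[C@@H]2[C@H](OC(C)=O)[C@@H]1OC(C)=O | intermediate
5 | (R)-2-methylbutanoic acid | CC[C@@H](C)C(=O)O | starting material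
6 | methyl (3R,4S,5S,6R)-5,6-diacetoxy-4-hydroxy-3-{[(2R)-2-methylbutanoyl]oxy}cyclohex-1-ene-1-carboxylate | COC(=O)C1=C[C@@H](OC(=O)[C@H](C)CC)[C@H](O)[C@H](OC(C)=O)[C@@H]1OC(C)=O | intermediate
7 | methyl (3R,4S,5R,6R)-5,6-diacetoxy-3-{[(2R)-2-methylbutanoyl]oxy}-4-(propanoyloxy)cyclohex-1-ene-1-carboxylate | COC(=O)C1=C[C@@H](OC(=O)[C@H](C)CC)[C@H](OC(=O)CC)[C@H](OC(C)=O)[C@@H]1OC(C)=O | intermediate
8 | monovalent copper ester enolate formed from 7 by hydride addition at C6 (O-bound; phosphine ligand not drawn) | COC(O[Cu])=C1[C@@H](OC(C)=O)[C@@H](OC(C)=O)[C@@H](OC(=O)CC)[C@H](OC(=O)[C@H](C)CC)C1 | intermediate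
9 | methyl (3R,4S,5R)-3-acetoxy-5-{[(2R)-2-methylbutanoyl]oxy}-4-(propanoyloxy)cyclohex-1-ene-1-carboxylate (CNP0403577.1) | CCC(=O)O[C@@H]1[C@H](OC(C)=O)C=C(C(=O)OC)C[C@H]1OC(=O)[C@H](C)CC | target

## Step count and risks

Total step count: 6. Longest linear sequence: 6 steps, from methyl benzoate 1; acid 5 is used as bought.

Steps most likely to fail:

1. Step 6. Hydrocupration of the trisubstituted ring enoate may be slow, and the product enoate may then be reduced further to the saturated ester. The enolate may also be protonated before it eliminates. Fallback, from 7 back to 9: the C6=C1 bond of 7 would be hydrogenated (H2, 5% Rh/Al2O3, EtOAc, rt; rhodium is chosen to limit allylic C–O hydrogenolysis) to methyl (2R,3R,4S,5R)-2,3-diacetoxy-5-{[(2R)-2-methylbutanoyl]oxy}-4-(propanoyloxy)cyclohexane-1-carboxylate F1, as either or both C1 epimers. DBU (1.1 equiv, CH2Cl2, 0 °C) should then effect E1cB loss of the C2 acetate, the only acyloxy group β to the ester α-carbon, to give 9.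

2. Step 4. The hindered α-branched acid may attack slowly, so that opening at C4 or an ionised pathway (loss of inversion at C5) competes. Acetyl migration from C3 to the freed C4 hydroxyl may also occur. Fallback, from 4 back to 6: the epoxide would be hydrolysed (HClO4 cat., THF/H2O, 0 °C), water entering anti at allylic C5, to methyl (3R,4S,5S,6R)-5,6-diacetoxy-3,4-dihydroxycyclohex-1-ene-1-carboxylate F2. The allylic C5 hydroxyl would then be acylated selectively with 5 under Steglich conditions (EDC·HCl, DMAP cat., CH2Cl2, −20 °C) to give 6. The C4 hydroxyl, flanked by two oxygenated carbons, is expected to react more slowly, as the central hydroxyl of shikimate esters does.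

3. Step 2. Hydroxyl direction may give incomplete facial selectivity, and diol 2 may dehydrate to phenols or dimerise by Diels–Alder reaction before it is epoxidised. Fallback, from 2 back to 4: 2 would first be acetylated (Ac2O, pyridine, 0 °C) to methyl (5S,6R)-5,6-diacetoxycyclohexa-1,3-diene-1-carboxylate F3. NBS in THF/H2O at 0 °C should form the bromonium ion on the face opposite the acetates, and water should open it trans to give methyl (3S,4R,5R,6R)-5,6-diacetoxy-4-bromo-3-hydroxycyclohex-1-ene-1-carboxylate F4; the regioisomeric trans-bromohydrin would converge on the same epoxide. Closure with Ag2O (THF, rt) then gives the syn epoxide 4 without passing through the free epoxy diol 3.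

## Further compounds

F1 | step 6 | methyl (2R,3R,4S,5R)-2,3-diacetoxy-5-{[(2R)-2-methylbutanoyl]oxy}-4-(propanoyloxy)cyclohexane-1-carboxylate (C1 epimers) | COC(=O)C1C[C@@H](OC(=O)[C@H](C)CC)[C@H](OC(=O)CC)[C@H](OC(C)=O)[C@@H]1OC(C)=O
F2 | step 4 | methyl (3R,4S,5S,6R)-5,6-diacetoxy-3,4-dihydroxycyclohex-1-ene-1-carboxylate | COC(=O)C1=C[C@@H](O)[C@H](O)[C@H](OC(C)=O)[C@@H]1OC(C)=O
F3 | step 2 | methyl (5S,6R)-5,6-diacetoxycyclohexa-1,3-diene-1-carboxylate | C1=CC=C(C(=O)OC)[C@@H](OC(C)=O)[C@H]1OC(C)=O
F4 | step 2 | methyl (3S,4R,5R,6R)-5,6-diacetoxy-4-bromo-3-hydroxycyclohex-1-ene-1-carboxylate | COC(=O)C1=C[C@H](O)[C@@H](Br)[C@H](OC(C)=O)[C@@H]1OC(C)=O
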